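## Structural features

The target (18) is a 2,3-dihydro-1H-indene in which ring A, a resorcinol ring with hydroxyls on C4 and C6, is fused through C3a and C7a to the five-membered ring B. Ring B carries three contiguous methine stereocentres: C1 bears a 4-hydroxybenzoyl group, C2 the 4-hydroxyphenyl ring C, and C3 (next to the oxygenated C4) the 3,5-dihydroxyphenyl ring D. The SMILES corresponds to (1R,2R,3R), with all three substituents on one face of ring B, which is the most crowded arrangement. These locants and ring letters are used for every intermediate in the discussion, whatever the numbering of its systematic name. The fragile points are H-1 (alpha to an aryl ketone and benzylic, so C1 can epimerise to the less strained trans isomer in acid or base), the doubly benzylic C3, the reducible aryl ketone and six oxidation-prone phenols. The real difficulty is to build the all-cis triad in the absolute sense by kinetic means and never to equilibrate C1 afterwards. The key step exploits the fact that ring B shares the C3a–C7a bond with ring A and has an aryl group on both C2 and C3. C7a can therefore carry boron, C3a can carry a diaryl ketone made of C3 and ring D, and C1–C2 with ring C and the future aroyl carbon can arrive as an internal alkyne.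

## Logic of the disconnections

**18 from 17.** The six phenolic O–H bonds are traced back to six O–CH2Ph bonds. The reason is that one neutral hydrogenolysis can then be the last operation, so the epimerisable C1 of the all-cis array meets neither acid nor base at the end. The gain is that every earlier intermediate is non-phenolic and compatible with organometallic reagents. The demand is that hydrogenolysis stops before the aryl ketone is reduced.

**17 from 16.** The C3–H bond is traced back to a C3–OH bond. A C3 carbinol is what a ketone-closing annulation delivers, and C3 is the one position where a cation is strongly stabilised (ring D, and ring A with oxygen ortho and para to C3a). The gain is that C3 need not be made directly as a C–H stereocentre. The demand is that hydride enters from the face of H-1 and H-2 and that the acid leaves the ketone and C1 alone.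

**16 from 15.** The C1–H and C2–H bonds are removed together, as one syn addition of hydrogen to a C1=C2 double bond. The C3 hydroxyl of 15 can bind a cationic iridium hydride and send both hydrogens to its own face, which places the aroyl group and ring C cis to each other and to ring D. The gain is large: three stereocentres collapse to the single quaternary C3 of 15, which cannot epimerise. The demand is a directed hydrogenation of a tetrasubstituted, conjugated alkene.

**15 from 14 and 13.** No skeletal bond is cut; the carbonyl of the aroyl carbon is traced back to a CH–O–Si group. If this carbon entered the annulation as a carbonyl, the alkyne would be polarised so that the aryl group adds to C2. At the alcohol level, as a bulky silyl ether, the carbon behaves as an alkyl substituent. The gain is control of regiochemistry. The cost is two functional-group steps, and the demand is that the allylic, para-alkoxybenzylic carbinol 14 is never exposed to acid.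

**13 from 7 and 12.** The C7a–C1 and C2–C3 bonds are cut and ring B opens. These two bonds attach all three substituted carbons of ring B to ring A in one catalytic event and create only C3. The gain is a convergent union of two fragments of similar size. The demands are rhodium on C2 after insertion, ring closure faster than protonolysis, and face selection at the ketone by the ligand.

**12 from 8 and 9 (through 10 and 11).** The bond between the carbinol carbon and the alkyne carbon is cut, together with the O–Si bond. The carbinol centre is made racemic on purpose: it is erased at 15, and in the ring-closing transition state it lies trans to rhodium, far from C3. Silylation in the same flask avoids isolating an acid-labile propargylic alcohol. The gain is one operation from two commercial compounds and no asymmetric step spent on a transient centre. The cost is that 13 and 14 are pairs of epimers that merge at 15.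

**7 from 6.** The C7a–B bond is traced back to a C7a–Br bond. Boron must come after the ketone, because the ketone is built with an organomagnesium reagent. Palladium-catalysed borylation with tetrahydroxydiboron gives the free boronic acid directly, whereas a diboron ester would give a boronate that needs a separate cleavage. The demand is oxidative addition next to a hindered ketone without protodeboronation of the product.

**6 from 5, and 5 from 3 and 1 (through 4); 3 from 1 (through 2).** The bond between C3 and ring D is cut to an aldehyde and an aryl Grignard reagent, and the C3a–C3 bond is cut to a formylation. Both aryl halves of 6 then come from the same commercial 1. The formyl group enters ortho to bromine and para to a benzyloxy group, which is exactly the C7a/C3a/C4/C6 pattern of ring A. The demand is the regiochemistry of the formylation.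

## Other disconnections considered

**Alternative 1:** The cut is the C2–C3 bond, traced back to a carbene at C3 and a C–H bond of a C2 methylene. In the forward step Rh2(R-PTAD)4 would decompose the diaryldiazomethane A2, and the donor/donor carbene would insert into C2–H to close ring B as the benzylidene indane A1 with rings C and D cis.
- In its favour: one C–C bond formation would set C2, C3, their cis relationship and their absolute sense under catalyst control. No cation at C3 and no hydroxyl removal are needed. On this point it is better than the chosen plan, which spends two reductions on the same two centres.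
- Against it: A1 has no oxygen on the aroyl carbon. The exocyclic alkene would need hydroboration–oxidation and alcohol oxidation, but both alkene carbons are benzylic, so regiochemistry is not secured and C1 would rest on substrate control only.
- Against it: benzyl ethers cannot be used, because a C3 carbene would insert into the O–CH2 bond of a C4 benzyloxy group to form a dihydrobenzofuran. Methyl ethers are therefore imposed, and the synthesis would end with a strong Lewis acid on the enolisable all-cis ketone, where the chosen plan ends with neutral hydrogenolysis.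
- Against it: A2 needs a trisubstituted alkene of defined geometry and a diazo group in one molecule, a longer linear preparation than 7 plus 12.
- Comparison: both plans close ring B at C2–C3 and set C3 by catalyst control, so they are equal there. The insertion is mechanistically more direct. The step count before and after the key step is expected to be higher and the end game harsher.

**Alternative 2:** The cuts are the C3–ring D bond and the C1–C2 bond. In the forward step Ni(OAc)2·4H2O with a chiral phosphinooxazoline would transfer ring D from the boronic acid A5 to C3 of the alkynyl ketoester A4. After E/Z isomerisation the alkenylnickel at C2 would add to the keto carbonyl and close ring B as the hydroxy ester A3, with a quaternary carbinol at C1.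
- In its favour: ring D enters as a simple arylboronic acid in the ring-forming step, the metal is cheap, and no propargylic leaving group is present. A3 also holds a non-epimerisable carbinol that could steer hydrogen to C2=C3, so on the robustness of the relay the two plans are equal.
- Against it: the carbinol sits on C1, which is a methine in the target. After directing, the hydroxyl must be removed alpha to a carbonyl, which passes through an enolate, so C1 would finally be set by protonation and not by the relay.
- Against it: the ester must be turned into an aryl ketone at a quaternary centre (amide, then aryl organometallic). A4 needs an alkyne between two ortho substituents, and the alkenylnickel must isomerise next to the C4 benzyloxy group.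
- Comparison: mechanistically both plans are an arylmetal addition to an alkyne followed by carbonyl capture (syn here, anti there), so they are equal in concept. Structurally the chosen plan brings the aroyl carbon with its aryl ring, one oxidation from the ketone. About three more operations would follow ring closure in this alternative.

**Alternative 3:** The cut is the C1–C2 bond, traced back to an aldehyde C–H bond and a 1,1-diarylethene. In the forward step a cationic rhodium catalyst (monovalent rhodium) from [Rh(cod)Cl]2, (R)-BINAP and AgBF4 would add the aldehyde C–H bond of A7 across the alkene and give the indanone A6 with C3 set.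
- In its favour: no stoichiometric by-product is formed, so atom economy is better than in a boronic acid annulation. C3 is made directly as the C–H centre of the target, with no deoxygenation. On both points it is better than the chosen plan. A7 also shares its early chemistry with 6.
- Against it: A6 has neither ring C nor the aroyl carbon. Both must be added later by C–C bond formation at C2 (enolate arylation) and C1 (enol triflate, carbonylative coupling), which leads to the indenyl ketone A8.
- Against it: in A8 the only stereocentre is C3–H, which is doubly benzylic, allylic and vinylogously alpha to the ketone. It can be lost through an indenyl anion under the basic coupling conditions. The final hydrogenation would be undirected and rely on ring D alone.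
- Against it: hydroacylation of a 1,1-diarylethene flanked by an ortho benzyloxy group has to compete with decarbonylation.
- Comparison: both plans use monovalent rhodium and set C3 by catalyst control (equal), and the step count is about equal. The chosen plan carries the chirality in a quaternary carbinol instead of a labile C–H centre and brings every ring B substituent in the ring-closing step.

Key step: step 6

Assumption: the sense of induction of a chiral diene at a diaryl ketone cannot be assigned in advance, so whichever of the two equally available mirror images of Ph-bod* gives the (1R) series in a pilot run is to be used in step 6.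

## Route

Step 1
Reactants: 1 1-bromo-3,5-bis(benzyloxy)benzene
Product: 3 2-bromo-4,6-bis(benzyloxy)benzaldehyde, via iminium chloride 2 (not isolated)
Conditions: POCl3, DMF, 0 → 80 °C; then aq. NaOAc, rt
Reagents that add atoms: N,N-dimethylformamide CN(C)C=O; water O
Why: Vilsmeier–Haack formylation; the chloroiminium ion should attack the position ortho to bromine and para to one benzyloxy group rather than the more hindered position between the two ethers, and hydrolysis of iminium 2 gives the aldehyde.

Step 2
Reactants: 1 1-bromo-3,5-bis(benzyloxy)benzene (second portion); 3 2-bromo-4,6-bis(benzyloxy)benzaldehyde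
Product: 5 rac-[2-bromo-4,6-bis(benzyloxy)phenyl][3,5-bis(benzyloxy)phenyl]methanol, via arylmagnesium bromide 4 (not isolated)
Conditions: Mg, I2 (cat.), THF, 50 °C; then 3, THF, 0 °C → rt; aq. NH4Cl
Reagents that add atoms: none
Why: Grignard addition of an aryl nucleophile to an aromatic aldehyde; the aryl bromide of 3 does not exchange with an arylmagnesium halide at this temperature, and the carbinol centre is oxidised in the next step, so it is left racemic.

Step 3
Reactants: 5 rac-[2-bromo-4,6-bis(benzyloxy)phenyl][3,5-bis(benzyloxy)phenyl]methanol
Product: 6 [2-bromo-4,6-bis(benzyloxy)phenyl][3,5-bis(benzyloxy)phenyl]methanone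
Conditions: Dess–Martin periodinane, CH2Cl2, 0 °C → rt
Reagents that add atoms: none
Why: Dess–Martin oxidation of a hindered diarylmethanol to the diaryl ketone; benzyl ethers and the aryl bromide are inert.

Step 4
Reactants: 6 [2-bromo-4,6-bis(benzyloxy)phenyl][3,5-bis(benzyloxy)phenyl]methanone
Product: 7 {3,5-bis(benzyloxy)-2-[3,5-bis(benzyloxy)benzoyl]phenyl}boronic acid
Conditions: B2(OH)4, second-generation XPhos palladacycle PdCl(XPhos)(2′-aminobiphenyl-2-yl) (2 mol %), XPhos (4 mol %), KOAc, EtOH, 80 °C; aqueous work-up
Reagents that add atoms: tetrahydroxydiboron OB(O)B(O)O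
Why: Miyaura-type borylation of an aryl bromide with tetrahydroxydiboron (oxidative addition to zerovalent palladium, acetate-assisted transfer of boron, reductive elimination); the boron sits meta to both ethers, so protodeboronation should be slow, and ethyl boronates formed in ethanol hydrolyse on work-up to the free acid.

Step 5
Reactants: 8 1-(benzyloxy)-4-ethynylbenzene; 9 4-(benzyloxy)benzaldehyde
Product: 12 rac-tert-butyl({1,3-bis[4-(benzyloxy)phenyl]prop-2-yn-1-yl}oxy)dimethylsilane, via lithium acetylide 10 (not isolated), via lithium alkoxide 11 (not isolated)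
Conditions: n-BuLi, THF, −78 °C; 9, −78 → 0 °C; TBSCl, imidazole, DMF, 0 °C → rt
Reagents that add atoms: tert-butyldimethylsilyl chloride CC(C)(C)[Si](C)(C)Cl
Why: acetylide addition to an aldehyde followed by O-silylation of the alkoxide in the same flask, so the ionisable propargylic alcohol is never isolated; the centre is racemic by design because it becomes a carbonyl carbon in step 8.

Step 6
Reactants: 7 {3,5-bis(benzyloxy)-2-[3,5-bis(benzyloxy)benzoyl]phenyl}boronic acid (1.5 equiv); 12 rac-tert-butyl({1,3-bis[4-(benzyloxy)phenyl]prop-2-yn-1-yl}oxy)dimethylsilane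
Product: 13 (1R)-5,7-bis(benzyloxy)-1-[3,5-bis(benzyloxy)phenyl]-2-[4-(benzyloxy)phenyl]-3-{[4-(benzyloxy)phenyl][(tert-butyldimethylsilyl)oxy]methyl}-1H-inden-1-ol, as the pair of epimers at the silyloxy carbon (carbinol carbon = C3 of the target, hydroxyl on the face opposite to ring D)
Conditions: [RhCl(C2H4)2]2 (2.5 mol %), Ph-bod* [2,5-diphenylbicyclo[2.2.2]octa-2,5-diene] (5.5 mol %, enantiomer giving (1R)-13), KOH (0.5 equiv), 1,4-dioxane/H2O (10:1), 60 °C
Reagents that add atoms: none
Why: KOH turns the chloride-bridged diene complex into a hydroxo complex of monovalent rhodium, which transmetalates with 7 to an arylrhodium at C7a; syn insertion of the alkyne of 12 puts C7a on C1 and rhodium on C2, the alkenylrhodium adds to the neighbouring diaryl ketone, and water cleaves the rhodium alkoxide and returns the hydroxo complex. The closest known reaction type is the rhodium-catalysed (3+2) annulation of 2-acylarylboronic acids with internal alkynes to 1H-inden-1-ols, for which chiral dienes give tertiary carbinols. Ring B closes by 5-exo-trig attack of C2 on the carbonyl carbon C3, after the intermolecular C7a–C1 bond. The only stereocentre made, C3, is set by the chiral diene, which selects the face of the ketone in the C–C bond-forming addition; the centre of 12 lies trans to rhodium on the far side of the alkene, so both epimers should take the same C3 configuration. The step needs rhodium on the aryl-bearing carbon C2: benzylic stabilisation by ring C favours this, and the bulky, poorly coordinating silyl ether neither guides rhodium to the other carbon nor offers a good beta-leaving group. Ring closure must also outrun protonolysis of the alkenylrhodium, which the five-atom distance to the ketone and the low water content favour. The excess of 7 covers any protodeboronation.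

Step 7
Reactants: 13 the silyl ether from step 6 (both epimers)
Product: 14 (1R)-5,7-bis(benzyloxy)-1-[3,5-bis(benzyloxy)phenyl]-2-[4-(benzyloxy)phenyl]-3-{[4-(benzyloxy)phenyl](hydroxy)methyl}-1H-inden-1-ol (both epimers at the secondary carbinol)
Conditions: TBAF, AcOH (1:1), THF, 0 °C → rt
Reagents that add atoms: none
Why: fluoride-mediated cleavage of a silyl ether; buffering with acetic acid keeps the medium near neutral, and the tertiary C3 carbinol does not ionise because the cation would be an antiaromatic indenyl cation.

Step 8
Reactants: 14 the diol from step 7 (both epimers)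
Product: 15 [(1R)-5,7-bis(benzyloxy)-1-[3,5-bis(benzyloxy)phenyl]-2-[4-(benzyloxy)phenyl]-1-hydroxy-1H-inden-3-yl][4-(benzyloxy)phenyl]methanone
Conditions: Dess–Martin periodinane, pyridine, CH2Cl2, 0 °C
Reagents that add atoms: none
Why: Dess–Martin oxidation of the secondary allylic, benzylic alcohol; the tertiary carbinol cannot be oxidised, pyridine buffers the acetic acid, and both epimers converge on one enone.

Step 9
Reactants: 15 the hydroxy enone from step 8
Product: 16 [(1R,2R,3S)-4,6-bis(benzyloxy)-3-[3,5-bis(benzyloxy)phenyl]-2-[4-(benzyloxy)phenyl]-3-hydroxy-2,3-dihydro-1H-inden-1-yl][4-(benzyloxy)phenyl]methanone (aroyl, ring C and ring D cis; hydroxyl, H-1 and H-2 on the other face)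
Conditions: [Ir(cod)(PCy3)(py)]PF6 (10 mol %), H2 (20 bar), CH2Cl2, rt
Reagents that add atoms: none
Why: hydroxyl-directed homogeneous hydrogenation; the cationic iridium centre binds the C3 hydroxyl and delivers both hydrogens to C1=C2 from that face, which sets C1 and C2 with the aroyl group and ring C cis to ring D. Tetrasubstituted cyclic allylic alcohols are within the scope of this catalyst, and the steric bias (hydroxyl smaller than ring D) points the same way.

Step 10
Reactants: 16 the hydroxy ketone from step 9
Product: 17 [(1R,2R,3R)-4,6-bis(benzyloxy)-3-[3,5-bis(benzyloxy)phenyl]-2-[4-(benzyloxy)phenyl]-2,3-dihydro-1H-inden-1-yl][4-(benzyloxy)phenyl]methanone (all-cis)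
Conditions: Et3SiH (5 equiv), TFA (5 equiv), CH2Cl2, −40 → 0 °C
Reagents that add atoms: none
Why: ionic hydrogenation; TFA ionises the tertiary, doubly benzylic carbinol (cation stabilised by the ortho and para benzyloxy groups of ring A) and Et3SiH delivers hydride to the open face that carries H-1 and H-2, anti to ring C and the aroyl group, which sets C3 with ring D cis to ring C. Low temperature and excess silane are chosen to keep the aryl ketone and C1 untouched; a cation that loses H-2 should be re-formed by protonation anti to the aroyl group and lead to the same product.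

Step 11
Reactants: 17 the hexabenzyl ether from step 10
Product: 18 [(1R,2R,3R)-3-(3,5-dihydroxyphenyl)-4,6-dihydroxy-2-(4-hydroxyphenyl)-2,3-dihydro-1H-inden-1-yl](4-hydroxyphenyl)methanone
Conditions: H2 (1 atm), Pd/C (10 %), EtOAc/MeOH, rt
Reagents that add atoms: none
Why: hydrogenolysis of six aryl benzyl ethers under neutral conditions, so the epimerisable C1 sees neither acid nor base; an electron-rich 4-hydroxyphenyl ketone is slow to reduce, and the reaction is to be stopped when hydrogen uptake for six benzyl groups ends.

## Compound list

1 | 1-bromo-3,5-bis(benzyloxy)benzene | Brc1cc(OCc2ccccc2)cc(OCc2ccccc2)c1 | starting material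
2 | N-{[2-bromo-4,6-bis(benzyloxy)phenyl]methylidene}-N-methylmethanaminium chloride (not isolated) | C[N+](C)=Cc1c(Br)cc(OCc2ccccc2)cc1OCc1ccccc1.[Cl-] | intermediate
3 | 2-bromo-4,6-bis(benzyloxy)benzaldehyde | O=Cc1c(Br)cc(OCc2ccccc2)cc1OCc1ccccc1 | intermediate
4 | [3,5-bis(benzyloxy)phenyl]magnesium bromide (not isolated) | Br[Mg]c1cc(OCc2ccccc2)cc(OCc2ccccc2)c1 | intermediate
5 | rac-[2-bromo-4,6-bis(benzyloxy)phenyl][3,5-bis(benzyloxy)phenyl]methanol | OC(c1cc(OCc2ccccc2)cc(OCc2ccccc2)c1)c1c(Br)cc(OCc2ccccc2)cc1OCc1ccccc1 | intermediate
6 | [2-bromo-4,6-bis(benzyloxy)phenyl][3,5-bis(benzyloxy)phenyl]methanone | O=C(c1cc(OCc2ccccc2)cc(OCc2ccccc2)c1)c1c(Br)cc(OCc2ccccc2)cc1OCc1ccccc1 | intermediate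
7 | {3,5-bis(benzyloxy)-2-[3,5-bis(benzyloxy)benzoyl]phenyl}boronic acid | OB(O)c1cc(OCc2ccccc2)cc(OCc2ccccc2)c1C(=O)c1cc(OCc2ccccc2)cc(OCc2ccccc2)c1 | intermediate
8 | 1-(benzyloxy)-4-ethynylbenzene | C#Cc1ccc(OCc2ccccc2)cc1 | starting material
9 | 4-(benzyloxy)benzaldehyde | O=Cc1ccc(OCc2ccccc2)cc1 | starting material
10 | lithium [4-(benzyloxy)phenyl]acetylide (not isolated) | [Li]C#Cc1ccc(OCc2ccccc2)cc1 | intermediate
11 | lithium rac-1,3-bis[4-(benzyloxy)phenyl]prop-2-yn-1-olate (not isolated) | [Li]OC(C#Cc1ccc(OCc2ccccc2)cc1)c1ccc(OCc2ccccc2)cc1 | intermediate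
12 | rac-tert-butyl({1,3-bis[4-(benzyloxy)phenyl]prop-2-yn-1-yl}oxy)dimethylsilane | CC(C)(C)[Si](C)(C)OC(C#Cc1ccc(OCc2ccccc2)cc1)c1ccc(OCc2ccccc2)cc1 | intermediate
13 | (1R)-5,7-bis(benzyloxy)-1-[3,5-bis(benzyloxy)phenyl]-2-[4-(benzyloxy)phenyl]-3-{[4-(benzyloxy)phenyl][(tert-butyldimethylsilyl)oxy]methyl}-1H-inden-1-ol, both epimers at the silyloxy carbon | CC(C)(C)[Si](C)(C)OC(c1ccc(OCc2ccccc2)cc1)C=1c2cc(OCc3ccccc3)cc(OCc3ccccc3)c2[C@@](O)(c2cc(OCc3ccccc3)cc(OCc3ccccc3)c2)C=1c1ccc(OCc2ccccc2)cc1 | intermediate
14 | (1R)-5,7-bis(benzyloxy)-1-[3,5-bis(benzyloxy)phenyl]-2-[4-(benzyloxy)phenyl]-3-{[4-(benzyloxy)phenyl](hydroxy)methyl}-1H-inden-1-ol, both epimers at the secondary carbinol | OC(c1ccc(OCc2ccccc2)cc1)C=1c2cc(OCc3ccccc3)cc(OCc3ccccc3)c2[C@@](O)(c2cc(OCc3ccccc3)cc(OCc3ccccc3)c2)C=1c1ccc(OCc2ccccc2)cc1 | intermediate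
15 | [(1R)-5,7-bis(benzyloxy)-1-[3,5-bis(benzyloxy)phenyl]-2-[4-(benzyloxy)phenyl]-1-hydroxy-1H-inden-3-yl][4-(benzyloxy)phenyl]methanone | O=C(c1ccc(OCc2ccccc2)cc1)C=1c2cc(OCc3ccccc3)cc(OCc3ccccc3)c2[C@@](O)(c2cc(OCc3ccccc3)cc(OCc3ccccc3)c2)C=1c1ccc(OCc2ccccc2)cc1 | intermediate
16 | [(1R,2R,3S)-4,6-bis(benzyloxy)-3-[3,5-bis(benzyloxy)phenyl]-2-[4-(benzyloxy)phenyl]-3-hydroxy-2,3-dihydro-1H-inden-1-yl][4-(benzyloxy)phenyl]methanone | O=C(c1ccc(OCc2ccccc2)cc1)[C@H]1c2cc(OCc3ccccc3)cc(OCc3ccccc3)c2[C@@](O)(c2cc(OCc3ccccc3)cc(OCc3ccccc3)c2)[C@H]1c1ccc(OCc2ccccc2)cc1 | intermediate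
17 | [(1R,2R,3R)-4,6-bis(benzyloxy)-3-[3,5-bis(benzyloxy)phenyl]-2-[4-(benzyloxy)phenyl]-2,3-dihydro-1H-inden-1-yl][4-(benzyloxy)phenyl]methanone | O=C(c1ccc(OCc2ccccc2)cc1)[C@H]1c2cc(OCc3ccccc3)cc(OCc3ccccc3)c2[C@@H](c2cc(OCc3ccccc3)cc(OCc3ccccc3)c2)[C@H]1c1ccc(OCc2ccccc2)cc1 | intermediate
18 | [(1R,2R,3R)-3-(3,5-dihydroxyphenyl)-4,6-dihydroxy-2-(4-hydroxyphenyl)-2,3-dihydro-1H-inden-1-yl](4-hydroxyphenyl)methanone | O=C(c1ccc(O)cc1)[C@H]1c2cc(O)cc(O)c2[C@@H](c2cc(O)cc(O)c2)[C@H]1c1ccc(O)cc1 | target

## Step count and least certain steps

Total: 11 steps. Longest linear sequence: 10 steps (steps 1, 2, 3, 4, 6, 7, 8, 9, 10 and 11, from 1).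

**Step 6 (key step).** The most likely failure is insertion of the alkyne in the reverse sense, because the branched propargylic substituent weakens the steric part of the aryl/alkyl bias. Rhodium next to the oxygenated carbon would then be lost by beta-silyloxy elimination to an allene. A second risk is protonolysis of the alkenylrhodium before it reaches the hindered, electron-rich ketone. The fallback removes the propargylic oxygen from the alkyne. It sets out from 8: palladium-catalysed coupling with 4-(benzyloxy)benzyl chloride (PdCl2(MeCN)2, XPhos, Cs2CO3, MeCN, 65 °C) would give 1-(benzyloxy)-4-{3-[4-(benzyloxy)phenyl]prop-1-yn-1-yl}benzene F1, a plain aryl/primary-alkyl alkyne without a beta-leaving group. Annulation of F1 with 7, run base-free with the preformed hydroxo complex [Rh(OH)(diene)]2 to avoid propargyl–allene isomerisation, would give (1R)-5,7-bis(benzyloxy)-3-[4-(benzyloxy)benzyl]-1-[3,5-bis(benzyloxy)phenyl]-2-[4-(benzyloxy)phenyl]-1H-inden-1-ol F2. Oxidation of its doubly activated methylene with DDQ in wet CH2Cl2 comes back to the route at 15.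

**Step 9.** The most likely failure is sluggish or incomplete hydrogenation, because the alkene is tetrasubstituted, crowded and electron-poor. Acid-promoted loss of the C3 hydroxyl of the product by the iridium hydride species is a second risk. The fallback hydrogenates before the carbonyl is made. It sets out from 13, whose electron-richer alkene has the C3 hydroxyl as sole director: the same iridium catalyst would give (1S,2R,3R)-5,7-bis(benzyloxy)-1-[3,5-bis(benzyloxy)phenyl]-2-[4-(benzyloxy)phenyl]-3-{[4-(benzyloxy)phenyl][(tert-butyldimethylsilyl)oxy]methyl}-2,3-dihydro-1H-inden-1-ol F3. TBAF/AcOH would give (1S,2R,3R)-5,7-bis(benzyloxy)-1-[3,5-bis(benzyloxy)phenyl]-2-[4-(benzyloxy)phenyl]-3-{[4-(benzyloxy)phenyl](hydroxy)methyl}-2,3-dihydro-1H-inden-1-ol F4, and Dess–Martin oxidation of its secondary alcohol comes back to the route at 16.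

**Step 10.** The most likely failure is diversion of the C3 cation: capture by the cis carbonyl oxygen followed by reductive ether formation, or acid-induced enolisation that epimerises C1. The fallback never forms the cation. It sets out from 16: acylation with methyl chlorooxoacetate (pyridine, DMAP, CH2Cl2, 0 °C) would give (1S,2R,3R)-3-[4-(benzyloxy)benzoyl]-5,7-bis(benzyloxy)-1-[3,5-bis(benzyloxy)phenyl]-2-[4-(benzyloxy)phenyl]-2,3-dihydro-1H-inden-1-yl methyl oxalate F5. Barton-type radical deoxygenation (Bu3SnH, AIBN, toluene, 90 °C) would give a doubly benzylic C3 radical that takes hydrogen from the same open face and comes back to the route at 17.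

**Step 4.** The most likely failure is protodeboronation or reduction of the C–Br bond in hot ethanol, since the free acid is formed next to a carbonyl group. The fallback changes the boron partner of the key step. It sets out from 6: Miyaura borylation with B2pin2 (PdCl2(dppf), KOAc, 1,4-dioxane, 90 °C) would give 2-{3,5-bis(benzyloxy)-2-[3,5-bis(benzyloxy)benzoyl]phenyl}-4,4,5,5-tetramethyl-1,3,2-dioxaborolane F6. F6 would be used directly with 12 under the rhodium conditions of step 6 at 80 °C and comes back to the route at 13.

**Step 11.** The most likely failure is over-reduction of the aryl ketone on palladium while the last benzyl groups are still being cleaved; epimerisation of C1 in the free hexaphenol on prolonged handling is a second risk. The fallback is non-reductive. It sets out from 17: BCl3 with pentamethylbenzene as benzyl-cation scavenger (CH2Cl2, −78 °C) would cleave the six aryl benzyl ethers by Lewis-acid dealkylation and comes back to the route at 18, with no new intermediate.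

## Further compounds

F1 | step 6 | 1-(benzyloxy)-4-{3-[4-(benzyloxy)phenyl]prop-1-yn-1-yl}benzene | C(C#Cc1ccc(OCc2ccccc2)cc1)c1ccc(OCc2ccccc2)cc1
F2 | step 6 | (1R)-5,7-bis(benzyloxy)-3-[4-(benzyloxy)benzyl]-1-[3,5-bis(benzyloxy)phenyl]-2-[4-(benzyloxy)phenyl]-1H-inden-1-ol | C(c1ccc(OCc2ccccc2)cc1)C=1c2cc(OCc3ccccc3)cc(OCc3ccccc3)c2[C@@](O)(c2cc(OCc3ccccc3)cc(OCc3ccccc3)c2)C=1c1ccc(OCc2ccccc2)cc1
F3 | step 9 | (1S,2R,3R)-5,7-bis(benzyloxy)-1-[3,5-bis(benzyloxy)phenyl]-2-[4-(benzyloxy)phenyl]-3-{[4-(benzyloxy)phenyl][(tert-butyldimethylsilyl)oxy]methyl}-2,3-dihydro-1H-inden-1-ol, both epimers at the silyloxy carbon | CC(C)(C)[Si](C)(C)OC(c1ccc(OCc2ccccc2)cc1)[C@H]1c2cc(OCc3ccccc3)cc(OCc3ccccc3)c2[C@@](O)(c2cc(OCc3ccccc3)cc(OCc3ccccc3)c2)[C@H]1c1ccc(OCc2ccccc2)cc1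
F4 | step 9 | (1S,2R,3R)-5,7-bis(benzyloxy)-1-[3,5-bis(benzyloxy)phenyl]-2-[4-(benzyloxy)phenyl]-3-{[4-(benzyloxy)phenyl](hydroxy)methyl}-2,3-dihydro-1H-inden-1-ol, both epimers at the secondary carbinol | OC(c1ccc(OCc2ccccc2)cc1)[C@H]1c2cc(OCc3ccccc3)cc(OCc3ccccc3)c2[C@@](O)(c2cc(OCc3ccccc3)cc(OCc3ccccc3)c2)[C@H]1c1ccc(OCc2ccccc2)cc1
F5 | step 10 | (1S,2R,3R)-3-[4-(benzyloxy)benzoyl]-5,7-bis(benzyloxy)-1-[3,5-bis(benzyloxy)phenyl]-2-[4-(benzyloxy)phenyl]-2,3-dihydro-1H-inden-1-yl methyl oxalate | O=C(c1ccc(OCc2ccccc2)cc1)[C@H]1c2cc(OCc3ccccc3)cc(OCc3ccccc3)c2[C@@](OC(=O)C(=O)OC)(c2cc(OCc3ccccc3)cc(OCc3ccccc3)c2)[C@H]1c1ccc(OCc2ccccc2)cc1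
F6 | step 4 | 2-{3,5-bis(benzyloxy)-2-[3,5-bis(benzyloxy)benzoyl]phenyl}-4,4,5,5-tetramethyl-1,3,2-dioxaborolane | CC1(C)OB(OC1(C)C)c1cc(OCc2ccccc2)cc(OCc2ccccc2)c1C(=O)c1cc(OCc2ccccc2)cc(OCc2ccccc2)c1
F0 | step 11 | none | none
A1 | alternative 1 | (1Z,2S,3R)-3-(3,5-dimethoxyphenyl)-4,6-dimethoxy-1-(4-methoxybenzylidene)-2-(4-methoxyphenyl)-2,3-dihydro-1H-indene | COc1ccc(cc1)/C=C1\c2cc(OC)cc(OC)c2[C@@H](c2cc(OC)cc(OC)c2)[C@H]1c1ccc(OC)cc1
A2 | alternative 1 | 1-[diazo(3,5-dimethoxyphenyl)methyl]-2-[(1Z)-1,3-bis(4-methoxyphenyl)prop-1-en-2-yl]-4,6-dimethoxybenzene | COc1ccc(cc1)/C=C(/Cc1ccc(OC)cc1)c1cc(OC)cc(OC)c1C(=[N+]=[N-])c1cc(OC)cc(OC)c1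
A3 | alternative 2 | methyl (1R)-4,6-bis(benzyloxy)-3-[3,5-bis(benzyloxy)phenyl]-2-[4-(benzyloxy)phenyl]-1-hydroxy-1H-indene-1-carboxylate | COC(=O)[C@@]1(O)c2cc(OCc3ccccc3)cc(OCc3ccccc3)c2C(c2cc(OCc3ccccc3)cc(OCc3ccccc3)c2)=C1c1ccc(OCc2ccccc2)cc1
A4 | alternative 2 | methyl (3,5-bis(benzyloxy)-2-{[4-(benzyloxy)phenyl]ethynyl}phenyl)(oxo)acetate | COC(=O)C(=O)c1cc(OCc2ccccc2)cc(OCc2ccccc2)c1C#Cc1ccc(OCc2ccccc2)cc1
A5 | alternative 2 | [3,5-bis(benzyloxy)phenyl]boronic acid | OB(O)c1cc(OCc2ccccc2)cc(OCc2ccccc2)c1
A6 | alternative 3 | (3R)-4,6-bis(benzyloxy)-3-[3,5-bis(benzyloxy)phenyl]-2,3-dihydro-1H-inden-1-one | O=C1c2cc(OCc3ccccc3)cc(OCc3ccccc3)c2[C@@H](c2cc(OCc3ccccc3)cc(OCc3ccccc3)c2)C1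
A7 | alternative 3 | 3,5-bis(benzyloxy)-2-{1-[3,5-bis(benzyloxy)phenyl]ethenyl}benzaldehyde | O=Cc1cc(OCc2ccccc2)cc(OCc2ccccc2)c1C(=C)c1cc(OCc2ccccc2)cc(OCc2ccccc2)c1
A8 | alternative 3 | [(1S)-5,7-bis(benzyloxy)-1-[3,5-bis(benzyloxy)phenyl]-2-[4-(benzyloxy)phenyl]-1H-inden-3-yl][4-(benzyloxy)phenyl]methanone | O=C(c1ccc(OCc2ccccc2)cc1)C=1c2cc(OCc3ccccc3)cc(OCc3ccccc3)c2[C@@H](c2cc(OCc3ccccc3)cc(OCc3ccccc3)c2)C=1c1ccc(OCc2ccccc2)cc1
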